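**Plan**

- Retrosynthesis first removes the γ-acetyl group and three benzyl ethers, then cuts the Cα–O bond. Cα is the benzylic carbon para to O4 of the guaiacyl ring (the carbon that becomes a quinone methide in lignin chemistry) and the Cγ oxygen stands 1,3 to it, so a carbonate on that oxygen can reach a Cα cation through a six-membered 1,3-dioxan-2-one.
- Further cuts: the Cβ–O4' aryl ether bond (aryl-lactate plus 5,7-di-O-benzyltricin), the guaiacyl C1–Cα bond (aryl Grignard plus glycidate C3), and ring C of the flavone (chalcone C=C, then O1–C2).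
- Forward: ring C is closed first; the three-carbon chain is attached to the guaiacyl ring, joined to the flavone 4'-oxygen, reduced at Cγ and carbonated; the oxidation closes the temporary dioxanone, which is then opened, acetylated at the γ-oxygen and debenzylated.
- Stereochemistry: Cβ comes from methyl (S)-glycidate and is inverted once in the Mitsunobu coupling; Cα is set from Cβ in the trans-selective ring closure.

Key step: step 11

Remark: Cα, Cβ and Cγ denote the benzylic carbon, the aryloxy-bearing carbon and the oxygenated methylene of the side chain; rings A, B and C are those of the flavone; the target SMILES is read as (αR,βS), the erythro isomer.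

Step 1
Reactants: 1 2',4',6'-trihydroxyacetophenone
Product: 2 1-[2,4-bis(benzyloxy)-6-hydroxyphenyl]ethanone
Conditions: BnBr (2.1 equiv), K2CO3, DMF, rt
Reagents that add atoms: benzyl bromide, BrCc1ccccc1
Why: Williamson etherification in which the hydroxyl that stays hydrogen-bonded to the acetyl carbonyl is the least nucleophilic and should be left free when two equivalents of halide are used.

Step 2
Reactants: 3 syringaldehyde
Product: 4 4-(allyloxy)-3,5-dimethoxybenzaldehyde
Conditions: allyl bromide, K2CO3, DMF, 60 °C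
Reagents that add atoms: allyl bromide, C=CCBr
Why: Williamson etherification of the acidic phenol gives an allyl ether that withstands hydroxide and can later be removed without touching benzyl ethers.

Step 3
Reactants: 2 1-[2,4-bis(benzyloxy)-6-hydroxyphenyl]ethanone; 4 4-(allyloxy)-3,5-dimethoxybenzaldehyde
Product: 5 (E)-3-[4-(allyloxy)-3,5-dimethoxyphenyl]-1-[2,4-bis(benzyloxy)-6-hydroxyphenyl]prop-2-en-1-one
Conditions: KOH (50% aq.), EtOH/THF, rt
Reagents that add atoms: none
Why: Claisen–Schmidt condensation of the acetophenone enolate with a non-enolisable aldehyde, followed by E1cB dehydration, should give the E-chalcone.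

Step 4
Reactants: 5 (E)-3-[4-(allyloxy)-3,5-dimethoxyphenyl]-1-[2,4-bis(benzyloxy)-6-hydroxyphenyl]prop-2-en-1-one
Product: 6 2-[4-(allyloxy)-3,5-dimethoxyphenyl]-5,7-bis(benzyloxy)-4H-chromen-4-one
Conditions: I2 (10 mol%), DMSO, 120 °C
Reagents that add atoms: none
Why: Iodine-catalysed oxidative cyclisation of a 2'-hydroxychalcone (6-endo oxa-Michael closure of ring C, then dehydrogenation with DMSO as terminal oxidant) is the standard flavone synthesis and tolerates aryl benzyl ethers; if the HI formed cleaves part of the allyl ether, the phenol released is simply the product of step 5.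

Step 5
Reactants: 6 2-[4-(allyloxy)-3,5-dimethoxyphenyl]-5,7-bis(benzyloxy)-4H-chromen-4-one
Product: 7 5,7-bis(benzyloxy)-2-(4-hydroxy-3,5-dimethoxyphenyl)-4H-chromen-4-one (5,7-di-O-benzyltricin)
Conditions: Pd(PPh3)4 (5 mol%), morpholine, THF, rt
Reagents that add atoms: none
Why: Tsuji–Trost deallylation, in which zerovalent palladium ionises the allyl aryl ether to a π-allyl complex that morpholine captures, frees the 4'-phenol while the benzyl ethers stay inert.

Step 6
Reactants: 8 4-bromo-2-methoxyphenol
Product: 9 1-(benzyloxy)-4-bromo-2-methoxybenzene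
Conditions: BnBr, K2CO3, DMF, rt
Reagents that add atoms: benzyl bromide, BrCc1ccccc1
Why: Williamson etherification of the phenol gives the benzyl ether needed for Grignard formation and for the final hydrogenolysis.

Step 7
Reactants: 9 1-(benzyloxy)-4-bromo-2-methoxybenzene; 10 methyl (2S)-oxirane-2-carboxylate (methyl (S)-glycidate)
Product: 12 methyl (2S)-3-[4-(benzyloxy)-3-methoxyphenyl]-2-hydroxypropanoate, via arylmagnesium bromide 11 (not isolated)
Conditions: Mg, THF, rt; then CuBr·SMe2 (10 mol%), 10, THF, −40 °C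
Reagents that add atoms: none
Why: Copper-catalysed Grignard opening of a glycidic ester occurs by SN2 attack at the unsubstituted C3 and should leave the ester intact at low temperature, so the C2 centre of the glycidate is carried over unchanged as the (S)-lactate.

Step 8
Reactants: 12 methyl (2S)-3-[4-(benzyloxy)-3-methoxyphenyl]-2-hydroxypropanoate; 7 5,7-bis(benzyloxy)-2-(4-hydroxy-3,5-dimethoxyphenyl)-4H-chromen-4-one
Product: 13 methyl (2R)-3-[4-(benzyloxy)-3-methoxyphenyl]-2-{4-[5,7-bis(benzyloxy)-4-oxo-4H-chromen-2-yl]-2,6-dimethoxyphenoxy}propanoate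
Conditions: PPh3, DIAD, THF, 0 °C to rt
Reagents that add atoms: none
Why: Mitsunobu etherification, in which the acidic 4'-phenol (vinylogous to the pyranone carbonyl) displaces the alkoxyphosphonium group of the α-hydroxy ester by SN2, should invert Cβ from S to R, the ester activation offsetting the two ortho-methoxy groups.

Step 9
Reactants: 13 methyl (2R)-3-[4-(benzyloxy)-3-methoxyphenyl]-2-{4-[5,7-bis(benzyloxy)-4-oxo-4H-chromen-2-yl]-2,6-dimethoxyphenoxy}propanoate
Product: 14 (2R)-3-[4-(benzyloxy)-3-methoxyphenyl]-2-{4-[5,7-bis(benzyloxy)-4-oxo-4H-chromen-2-yl]-2,6-dimethoxyphenoxy}propan-1-ol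
Conditions: NaBH4, THF/MeOH, 0 °C to rt
Reagents that add atoms: none
Why: Borohydride reduction of an activated α-aryloxy ester should proceed cold, before the ester can enolise, while the flavone carbonyl, a vinylogous ester deactivated by the 5,7-dialkoxy donors, does not respond to NaBH4.

Step 10
Reactants: 14 (2R)-3-[4-(benzyloxy)-3-methoxyphenyl]-2-{4-[5,7-bis(benzyloxy)-4-oxo-4H-chromen-2-yl]-2,6-dimethoxyphenoxy}propan-1-ol
Product: 15 tert-butyl (2R)-3-[4-(benzyloxy)-3-methoxyphenyl]-2-{4-[5,7-bis(benzyloxy)-4-oxo-4H-chromen-2-yl]-2,6-dimethoxyphenoxy}propyl carbonate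
Conditions: Boc2O, DMAP (cat.), CH2Cl2, rt
Reagents that add atoms: di-tert-butyl dicarbonate, CC(C)(C)OC(=O)OC(=O)OC(C)(C)C
Why: DMAP-catalysed acylation of the primary alcohol with Boc2O gives the mixed tert-butyl carbonate that serves as the tethered oxygen donor.

Step 11
Reactants: 15 tert-butyl (2R)-3-[4-(benzyloxy)-3-methoxyphenyl]-2-{4-[5,7-bis(benzyloxy)-4-oxo-4H-chromen-2-yl]-2,6-dimethoxyphenoxy}propyl carbonate
Product: 16 (4R,5S)-4-[4-(benzyloxy)-3-methoxyphenyl]-5-{4-[5,7-bis(benzyloxy)-4-oxo-4H-chromen-2-yl]-2,6-dimethoxyphenoxy}-1,3-dioxan-2-one (trans)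
Conditions: DDQ (1.5 equiv), 2,6-dichloropyridine, 4 Å MS, ClCH2CH2Cl, rt to 60 °C
Reagents that add atoms: none
Why: Proposed new method: DDQ forms a charge-transfer complex with the 4-benzyloxy-3-methoxyphenyl ring and removes a hydride (electron, proton, electron) from Cα to give a para-benzyloxy-stabilised benzylic cation, an O-benzylated quinone methide oxocarbenium ion; the carbonyl oxygen of the Cγ tert-butyl carbonate adds to Cα and the resulting 2-tert-butoxy-1,3-dioxan-2-ylium ion sheds isobutene, the proton going to DDQH−. The closest known reactions are DDQ-mediated benzylic C–H oxygenations of alkoxyarenes by a tethered oxygen nucleophile (oxidative lactonisation and etherification) and the capture of carbocations or iodonium ions by tert-butyl carbonates with loss of isobutene, which have not been combined on a β-aryloxy alkylarene. The 1,3-dioxan-2-one ring closes in a 6-exo-trig mode, oxygen attacking the exocyclic cationic carbon Cα through a chair-like six-membered transition state. The new stereocentre at Cα is controlled by the existing Cβ centre: with the aryl group on Cα and the aryloxy group on Cβ both equatorial the closure should give the trans (4R,5S) ring, which corresponds to the erythro (αR,βS) diol (Cβ is unchanged in space, its descriptor turning from R to S because oxygenated Cα now outranks Cγ), and re-ionisation of the para-alkoxybenzylic C–O bond under the mildly acidic conditions would let any cis isomer drain to the more stable trans one. The step needs site selectivity, which the substrate secures because the guaiacyl ring is the only arene not conjugated to the pyranone carbonyl and so the easiest to oxidise, Cα–H2 are the only benzylic hydrogens para to an ether oxygen on that ring, the OCH2Ph hydrogens sit on unactivated phenyl rings, and the carbonate oxygen now on Cα deactivates the product towards a second hydride loss. Loss of the Cβ proton to an enol ether is held back by the intramolecular six-membered delivery of the nucleophile and by the non-basic buffer 2,6-dichloropyridine.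

Step 12
Reactants: 16 (4R,5S)-4-[4-(benzyloxy)-3-methoxyphenyl]-5-{4-[5,7-bis(benzyloxy)-4-oxo-4H-chromen-2-yl]-2,6-dimethoxyphenoxy}-1,3-dioxan-2-one
Product: 17 (1R,2S)-1-[4-(benzyloxy)-3-methoxyphenyl]-2-{4-[5,7-bis(benzyloxy)-4-oxo-4H-chromen-2-yl]-2,6-dimethoxyphenoxy}propane-1,3-diol (erythro)
Conditions: K2CO3, MeOH/THF, 0 °C to rt
Reagents that add atoms: none
Why: Base-catalysed transesterification of the cyclic carbonate with methanol proceeds by acyl–oxygen cleavage, so neither stereocentre is touched, and the benzyl ether on the guaiacyl oxygen rules out quinone methide formation and hence epimerisation at Cα.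

Step 13
Reactants: 17 (1R,2S)-1-[4-(benzyloxy)-3-methoxyphenyl]-2-{4-[5,7-bis(benzyloxy)-4-oxo-4H-chromen-2-yl]-2,6-dimethoxyphenoxy}propane-1,3-diol
Product: 18 (2S,3R)-3-[4-(benzyloxy)-3-methoxyphenyl]-2-{4-[5,7-bis(benzyloxy)-4-oxo-4H-chromen-2-yl]-2,6-dimethoxyphenoxy}-3-hydroxypropyl acetate
Conditions: AcCl (1.05 equiv), 2,4,6-collidine, CH2Cl2, −78 °C
Reagents that add atoms: acetyl chloride, CC(=O)Cl
Why: Kinetically selective acylation with acetyl chloride and a hindered pyridine base at low temperature should take the primary γ-hydroxyl in preference to the secondary benzylic hydroxyl, which is shielded by the neighbouring aryloxy group.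

Step 14
Reactants: 18 (2S,3R)-3-[4-(benzyloxy)-3-methoxyphenyl]-2-{4-[5,7-bis(benzyloxy)-4-oxo-4H-chromen-2-yl]-2,6-dimethoxyphenoxy}-3-hydroxypropyl acetate
Product: 19 (2S,3R)-2-[4-(5,7-dihydroxy-4-oxo-4H-chromen-2-yl)-2,6-dimethoxyphenoxy]-3-hydroxy-3-(4-hydroxy-3-methoxyphenyl)propyl acetate (target)
Conditions: H2 (1 atm), Pd/C (10%), EtOAc/THF, rt
Reagents that add atoms: none
Why: Catalytic hydrogenolysis cleaves the three aryl benzyl ethers much faster than the secondary benzylic C–OH bond or the flavone C2=C3 bond, and the neutral aprotic medium should prevent acetyl migration, so both stereocentres are kept.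

**Compound list**

1 | 2',4',6'-trihydroxyacetophenone | CC(=O)c1c(O)cc(O)cc1O | starting material
2 | 1-[2,4-bis(benzyloxy)-6-hydroxyphenyl]ethanone | CC(=O)c1c(O)cc(OCc2ccccc2)cc1OCc1ccccc1 | intermediate
3 | syringaldehyde | COc1cc(C=O)cc(OC)c1O | starting material
4 | 4-(allyloxy)-3,5-dimethoxybenzaldehyde | COc1cc(C=O)cc(OC)c1OCC=C | intermediate
5 | (E)-3-[4-(allyloxy)-3,5-dimethoxyphenyl]-1-[2,4-bis(benzyloxy)-6-hydroxyphenyl]prop-2-en-1-one | COc1cc(/C=C/C(=O)c2c(O)cc(OCc3ccccc3)cc2OCc2ccccc2)cc(OC)c1OCC=C | intermediate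
6 | 2-[4-(allyloxy)-3,5-dimethoxyphenyl]-5,7-bis(benzyloxy)-4H-chromen-4-one | COc1cc(-c2cc(=O)c3c(OCc4ccccc4)cc(OCc4ccccc4)cc3o2)cc(OC)c1OCC=C | intermediate
7 | 5,7-bis(benzyloxy)-2-(4-hydroxy-3,5-dimethoxyphenyl)-4H-chromen-4-one | COc1cc(-c2cc(=O)c3c(OCc4ccccc4)cc(OCc4ccccc4)cc3o2)cc(OC)c1O | intermediate
8 | 4-bromo-2-methoxyphenol | COc1cc(Br)ccc1O | starting material
9 | 1-(benzyloxy)-4-bromo-2-methoxybenzene | COc1cc(Br)ccc1OCc1ccccc1 | intermediate
10 | methyl (2S)-oxirane-2-carboxylate | COC(=O)[C@@H]1CO1 | starting material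
11 | [4-(benzyloxy)-3-methoxyphenyl]magnesium bromide | COc1cc([Mg]Br)ccc1OCc1ccccc1 | intermediate
12 | methyl (2S)-3-[4-(benzyloxy)-3-methoxyphenyl]-2-hydroxypropanoate | COc1cc(C[C@@H](C(=O)OC)O)ccc1OCc1ccccc1 | intermediate
13 | methyl (2R)-3-[4-(benzyloxy)-3-methoxyphenyl]-2-{4-[5,7-bis(benzyloxy)-4-oxo-4H-chromen-2-yl]-2,6-dimethoxyphenoxy}propanoate | COc1cc(C[C@H](C(=O)OC)Oc2c(OC)cc(-c3cc(=O)c4c(OCc5ccccc5)cc(OCc5ccccc5)cc4o3)cc2OC)ccc1OCc1ccccc1 | intermediate
14 | (2R)-3-[4-(benzyloxy)-3-methoxyphenyl]-2-{4-[5,7-bis(benzyloxy)-4-oxo-4H-chromen-2-yl]-2,6-dimethoxyphenoxy}propan-1-ol | COc1cc(C[C@H](CO)Oc2c(OC)cc(-c3cc(=O)c4c(OCc5ccccc5)cc(OCc5ccccc5)cc4o3)cc2OC)ccc1OCc1ccccc1 | intermediate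
15 | tert-butyl (2R)-3-[4-(benzyloxy)-3-methoxyphenyl]-2-{4-[5,7-bis(benzyloxy)-4-oxo-4H-chromen-2-yl]-2,6-dimethoxyphenoxy}propyl carbonate | COc1cc(C[C@H](COC(=O)OC(C)(C)C)Oc2c(OC)cc(-c3cc(=O)c4c(OCc5ccccc5)cc(OCc5ccccc5)cc4o3)cc2OC)ccc1OCc1ccccc1 | intermediate
16 | (4R,5S)-4-[4-(benzyloxy)-3-methoxyphenyl]-5-{4-[5,7-bis(benzyloxy)-4-oxo-4H-chromen-2-yl]-2,6-dimethoxyphenoxy}-1,3-dioxan-2-one | O=C1OC[C@H](Oc2c(OC)cc(-c3cc(=O)c4c(OCc5ccccc5)cc(OCc5ccccc5)cc4o3)cc2OC)[C@@H](c2ccc(OCc3ccccc3)c(OC)c2)O1 | intermediate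
17 | (1R,2S)-1-[4-(benzyloxy)-3-methoxyphenyl]-2-{4-[5,7-bis(benzyloxy)-4-oxo-4H-chromen-2-yl]-2,6-dimethoxyphenoxy}propane-1,3-diol | COc1cc([C@@H](O)[C@H](CO)Oc2c(OC)cc(-c3cc(=O)c4c(OCc5ccccc5)cc(OCc5ccccc5)cc4o3)cc2OC)ccc1OCc1ccccc1 | intermediate
18 | (2S,3R)-3-[4-(benzyloxy)-3-methoxyphenyl]-2-{4-[5,7-bis(benzyloxy)-4-oxo-4H-chromen-2-yl]-2,6-dimethoxyphenoxy}-3-hydroxypropyl acetate | COc1cc([C@@H](O)[C@H](COC(C)=O)Oc2c(OC)cc(-c3cc(=O)c4c(OCc5ccccc5)cc(OCc5ccccc5)cc4o3)cc2OC)ccc1OCc1ccccc1 | intermediate
19 | (2S,3R)-2-[4-(5,7-dihydroxy-4-oxo-4H-chromen-2-yl)-2,6-dimethoxyphenoxy]-3-hydroxy-3-(4-hydroxy-3-methoxyphenyl)propyl acetate | COc1cc([C@@H](O)[C@H](COC(C)=O)Oc2c(OC)cc(-c3cc(=O)c4c(O)cc(O)cc4o3)cc2OC)ccc1O | target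

**Step count and risks**

Total steps: 14. Longest linear sequence: 11 steps (steps 1, 3, 4, 5 and 8 to 14, from compound 1 to compound 19).

Steps most likely to fail:

1. Step 11. Capture of the Cα cation by the carbonate may lose out to proton loss from Cβ, or the closure may show poor facial selectivity at Cα. The fallback sets out from alcohol 14 and returns at diol 17, using known chemistry. DDQ (2.5 equiv) in CH2Cl2/H2O at rt, the established oxidation of 4-alkoxyaryl alkanes through the benzylic alcohol to the aryl ketone in wet solvent, would give (2S)-1-[4-(benzyloxy)-3-methoxyphenyl]-2-{4-[5,7-bis(benzyloxy)-4-oxo-4H-chromen-2-yl]-2,6-dimethoxyphenoxy}-3-hydroxypropan-1-one F1. Reduction with Zn(BH4)2 in Et2O/THF at −20 °C, a non-basic hydride that should not enolise the α-aryloxy ketone, would then set Cα under chelation of zinc between the carbonyl and the aryl ether oxygen and should give erythro diol 17, any threo isomer being removed by chromatography.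

2. Step 8. Slow substitution by the di-ortho-substituted phenol may let elimination to the cinnamate and alkylation of the reduced azodicarboxylate compete, with possible erosion of configuration. The fallback sets out from lactate 12 and returns at ester 13. Tf2O and 2,6-lutidine in CH2Cl2 at −78 °C would give methyl (2S)-3-[4-(benzyloxy)-3-methoxyphenyl]-2-{[(trifluoromethyl)sulfonyl]oxy}propanoate F2. Its displacement by the potassium phenoxide of 7 (K2CO3, MeCN, 0 °C to rt), the known SN2 reaction of α-triflyloxy esters with phenoxides, proceeds with inversion and should give 13 without a phosphonium intermediate.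

3. Step 13. Acylation may run on to the benzylic hydroxyl, or the acetyl group may migrate between the two 1,3-related oxygens. The fallback sets out from diol 17 and returns at target 19, leaving out 18. Hydrogenolysis (H2, Pd/C, EtOAc/THF) would first give (1R,2S)-2-[4-(5,7-dihydroxy-4-oxo-4H-chromen-2-yl)-2,6-dimethoxyphenoxy]-1-(4-hydroxy-3-methoxyphenyl)propane-1,3-diol F3. Transesterification with vinyl acetate catalysed by immobilised Candida antarctica lipase B in THF at 40 °C, which acylates primary aliphatic hydroxyls in preference to phenols and hindered secondary alcohols, should then place the acetate on the γ-oxygen only.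

Further compounds
F1 | step 11 | (2S)-1-[4-(benzyloxy)-3-methoxyphenyl]-2-{4-[5,7-bis(benzyloxy)-4-oxo-4H-chromen-2-yl]-2,6-dimethoxyphenoxy}-3-hydroxypropan-1-one | COc1cc(C(=O)[C@H](CO)Oc2c(OC)cc(-c3cc(=O)c4c(OCc5ccccc5)cc(OCc5ccccc5)cc4o3)cc2OC)ccc1OCc1ccccc1
F2 | step 8 | methyl (2S)-3-[4-(benzyloxy)-3-methoxyphenyl]-2-{[(trifluoromethyl)sulfonyl]oxy}propanoate | COc1cc(C[C@@H](C(=O)OC)OS(=O)(=O)C(F)(F)F)ccc1OCc1ccccc1
F3 | step 13 | (1R,2S)-2-[4-(5,7-dihydroxy-4-oxo-4H-chromen-2-yl)-2,6-dimethoxyphenoxy]-1-(4-hydroxy-3-methoxyphenyl)propane-1,3-diol | COc1cc([C@@H](O)[C@H](CO)Oc2c(OC)cc(-c3cc(=O)c4c(O)cc(O)cc4o3)cc2OC)ccc1O
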